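## Retrosynthetic overview

1. Last operation: C3-acylation of the preformed (6R)-6-methyloxane-2,4-dione **20** with side-chain acid **17**, then release of the β-hydroxy acid from its acetonide (dioxanone) in the same flask.
2. **17** comes from oxidative cleavage of the isopropylidene terminus of **13**, which is the masked C9 carbonyl carbon.
3. Key bond C2–C3 (α-carbon of the acid): trans-epoxy acid **6** serves as an α-cation (enolonium-type) equivalent of the carboxylic acid and is opened at C2 by homocitronellyl cuprate **12**. Inversion sets C2, the carbinol centre is carried over, and the anti β-hydroxy acid forms without an auxiliary.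
4. **6** comes from (S)-2-methylbutan-1-ol by Sharpless epoxidation; **12** from (R)-citronellal (C6 methyl centre); **20** from methyl (R)-3-hydroxybutanoate.
5. Rings: the dihydropyranone, the only ring of the target, is made first and separately (steps 10–11). The dioxanone is temporary (made in step 8, removed in step 12).

Assumption: the SMILES is read as absolute configuration, i.e. (2R,6S)-2-[(1R,2S)-1-hydroxy-2-methylbutyl]-9-[(6R)-4-hydroxy-6-methyl-2-oxo-5,6-dihydro-2H-pyran-3-yl]-6-methyl-9-oxononanoic acid, drawn as the 4-hydroxy enol tautomer. This route is a paper design and has not been run; the regiochemistry claimed for step 7 rests on recalled precedent for cuprate openings of glycidic acids and esters.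

## Route

Step 1
Reactants: 1 (S)-2-methylbutan-1-ol
Product: 3 ethyl (2E,4S)-4-methylhex-2-enoate, via (S)-2-methylbutanal 2 (not isolated)
Conditions: TEMPO (10 mol %), PhI(OAc)2 (1.1 equiv), CH2Cl2, rt; then Ph3P=CHCO2Et (1.5 equiv), rt
Reagents that add atoms: ethyl (triphenylphosphoranylidene)acetate CCOC(=O)C=P(c1ccccc1)(c1ccccc1)c1ccccc1
Why: TEMPO/PhI(OAc)2 oxidation stops at the aldehyde under non-epimerising conditions and the stabilised ylide traps it in situ in an E-selective Wittig olefination, so the volatile, configurationally labile aldehyde is never isolated and the (S) centre of 1 is carried through.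

Step 2
Reactants: 3 ethyl (2E,4S)-4-methylhex-2-enoate
Product: 4 (2E,4S)-4-methylhex-2-en-1-ol
Conditions: DIBAL-H (2.3 equiv), CH2Cl2, −78 → −20 °C; Rochelle salt
Reagents that add atoms: none
Why: DIBAL-H 1,2-reduction of the enoate gives the (E)-allylic alcohol needed for directed epoxidation, with no stereocentre touched.

Step 3
Reactants: 4 (2E,4S)-4-methylhex-2-en-1-ol
Product: 5 [(2R,3R)-3-[(2S)-butan-2-yl]oxiran-2-yl]methanol
Conditions: Ti(OiPr)4 (10 mol %), D-(−)-diethyl tartrate (12 mol %), t-BuOOH (2 equiv), 4 Å MS, CH2Cl2, −20 °C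
Reagents that add atoms: tert-butyl hydroperoxide CC(C)(C)OO
Why: Sharpless asymmetric epoxidation, where the D-(−)-tartrate catalyst delivers oxygen to the face that gives the (2R,3R) trans-epoxide under reagent control (the remote C4 methyl exerts only a small bias).

Step 4
Reactants: 5 [(2R,3R)-3-[(2S)-butan-2-yl]oxiran-2-yl]methanol
Product: 6 (2S,3R)-3-[(2S)-butan-2-yl]oxirane-2-carboxylic acid
Conditions: RuCl3·xH2O (2 mol %), NaIO4 (3 equiv), CCl4/MeCN/H2O, rt
Reagents that add atoms: water O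
Why: Catalytic RuO4 oxidation of the primary alcohol through the aldehyde hydrate gives the glycidic acid without touching the epoxide (C2 changes from R to S by CIP priority only).

Step 5
Reactants: 7 (R)-citronellal
Product: 8 (4R)-4,8-dimethylnona-1,7-diene
Conditions: Ph3PCH3Br (1.3 equiv), KOtBu (1.25 equiv), THF, 0 °C → rt
Reagents that add atoms: methylenetriphenylphosphorane C=P(c1ccccc1)(c1ccccc1)c1ccccc1 (from methyltriphenylphosphonium bromide C[P+](c1ccccc1)(c1ccccc1)c1ccccc1.[Br-])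
Why: Wittig methylenation of the unhindered aldehyde adds the one carbon that becomes C3 of the target, and the β-methyl centre is not enolisable.

Step 6
Reactants: 8 (4R)-4,8-dimethylnona-1,7-diene
Product: 10 (6R)-9-iodo-2,6-dimethylnon-2-ene, via alkylzirconocene chloride 9 (not isolated)
Conditions: Cp2Zr(H)Cl (1.2 equiv), THF, rt; then I2 (1.2 equiv), 0 °C
Reagents that add atoms: iodine II
Why: Schwartz hydrozirconation is anti-Markovnikov and selective for the terminal alkene over the trisubstituted one, and iodinolysis of the C–Zr bond gives the primary iodide.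

Step 7
Reactants: 10 (6R)-9-iodo-2,6-dimethylnon-2-ene; 6 (2S,3R)-3-[(2S)-butan-2-yl]oxirane-2-carboxylic acid
Product: 13 (2R,3R,4S)-2-[(4S)-4,8-dimethylnon-7-en-1-yl]-3-hydroxy-4-methylhexanoic acid, via alkyllithium 11 (not isolated), via lithium dialkylcuprate 12 (not isolated)
Conditions: 10 (3.0 equiv), t-BuLi (6.0 equiv), Et2O/pentane, −78 °C; CuI (1.5 equiv), −78 → −35 °C; then Li salt of 6 [6 (1.0 equiv), LiHMDS (1.0 equiv), THF, −78 °C], −35 → 0 °C; aq. NH4Cl, HCl to pH 3
Reagents that add atoms: none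
Why: After iodine–lithium exchange and Gilman cuprate formation, the soft cuprate opens the epoxy carboxylate by SN2 at C2, the carbon α to the carboxylate (activated, and C3 is shielded by the sec-butyl group), so the α-carbon of the acid reacts as an electrophile; inversion at C2 sets that centre as R, C3 is retained, and the anti 2-alkyl-3-hydroxy acid forms directly (organocuprate epoxide opening).

Step 8
Reactants: 13 (2R,3R,4S)-2-[(4S)-4,8-dimethylnon-7-en-1-yl]-3-hydroxy-4-methylhexanoic acid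
Product: 14 (5R,6R)-6-[(2S)-butan-2-yl]-5-[(4S)-4,8-dimethylnon-7-en-1-yl]-2,2-dimethyl-1,3-dioxan-4-one
Conditions: 2-methoxypropene (4 equiv), PPTS (10 mol %), CH2Cl2, 0 °C → rt
Reagents that add atoms: 2-methoxypropene COC(C)=C
Why: Acid-catalysed transacetalisation closes the six-membered acetonide (1,3-dioxan-4-one), masking OH and CO2H in one step without touching a stereocentre.

Step 9
Reactants: 14 (5R,6R)-6-[(2S)-butan-2-yl]-5-[(4S)-4,8-dimethylnon-7-en-1-yl]-2,2-dimethyl-1,3-dioxan-4-one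
Product: 17 (4S)-7-[(5R,6R)-6-[(2S)-butan-2-yl]-2,2-dimethyl-4-oxo-1,3-dioxan-5-yl]-4-methylheptanoic acid, via ozonide 15 (not isolated), via aldehyde 16 (not isolated)
Conditions: O3, CH2Cl2, −78 °C; PPh3 (1.2 equiv), → rt; then NaClO2, NaH2PO4, 2-methyl-2-butene, t-BuOH/H2O, 0 °C
Reagents that add atoms: ozone [O-][O+]=O; sodium chlorite [Na+].[O-]Cl=O
Why: Ozonolysis (Criegee) of the only C=C with phosphine reduction of the ozonide, followed by buffered Pinnick oxidation, turns the isopropylidene terminus into the carboxyl that becomes the C9 ketone carbon, under conditions too mild to epimerise the α-centre.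

Step 10
Reactants: 18 methyl (3R)-3-hydroxybutanoate
Product: 19 tert-butyl (5R)-5-hydroxy-3-oxohexanoate
Conditions: t-BuOAc (3.3 equiv), LDA (3.3 equiv), THF, −78 °C; then 18, −78 → −20 °C; aq. NH4Cl
Reagents that add atoms: tert-butyl acetate CC(=O)OC(C)(C)C
Why: Crossed Claisen condensation of the ester with excess lithium enolate (the first equivalent deprotonates the hydroxyl) gives the δ-hydroxy-β-keto ester with the (R) centre untouched.

Step 11
Reactants: 19 tert-butyl (5R)-5-hydroxy-3-oxohexanoate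
Product: 20 (6R)-6-methyloxane-2,4-dione
Conditions: TFA/CH2Cl2 (1:4), rt
Reagents that add atoms: none
Why: Acidolysis of the tert-butyl ester and spontaneous δ-lactonisation close the dihydropyranone ring with the carbinol centre retained.

Step 12
Reactants: 17 (4S)-7-[(5R,6R)-6-[(2S)-butan-2-yl]-2,2-dimethyl-4-oxo-1,3-dioxan-5-yl]-4-methylheptanoic acid; 20 (6R)-6-methyloxane-2,4-dione
Product: 23 (2R,6S)-2-[(1R,2S)-1-hydroxy-2-methylbutyl]-9-[(6R)-4-hydroxy-6-methyl-2-oxo-5,6-dihydro-2H-pyran-3-yl]-6-methyl-9-oxononanoic acid, via enol ester 21 (not isolated), via acyl dioxanone 22 (not isolated)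
Conditions: DCC (1.3 equiv), DMAP (1.5 equiv), CH2Cl2, 0 °C → rt; then TFA/H2O (10:1) added, rt
Reagents that add atoms: none
Why: Steglich O-acylation of the enol is followed by DMAP-mediated O→C acyl migration (Fries-type) to the chelated 3-acyl tricarbonyl, and aqueous acid then hydrolyses the ketal-ester to free the β-hydroxy acid without touching any stereocentre.

## Compound list

1 | (S)-2-methylbutan-1-ol | CC[C@H](C)CO | starting material
2 | (S)-2-methylbutanal | CC[C@H](C)C=O | intermediate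
3 | ethyl (2E,4S)-4-methylhex-2-enoate | CC[C@H](C)/C=C/C(=O)OCC | intermediate
4 | (2E,4S)-4-methylhex-2-en-1-ol | CC[C@H](C)/C=C/CO | intermediate
5 | [(2R,3R)-3-[(2S)-butan-2-yl]oxiran-2-yl]methanol | CC[C@H](C)[C@H]1O[C@@H]1CO | intermediate
6 | (2S,3R)-3-[(2S)-butan-2-yl]oxirane-2-carboxylic acid | CC[C@H](C)[C@H]1O[C@@H]1C(=O)O | intermediate
7 | (R)-citronellal, (3R)-3,7-dimethyloct-6-enal | C[C@H](CCC=C(C)C)CC=O | starting material
8 | (4R)-4,8-dimethylnona-1,7-diene | C[C@H](CCC=C(C)C)CC=C | intermediate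
9 | chloro[(4R)-4,8-dimethylnon-7-en-1-yl]bis(cyclopentadienyl)zirconium | C[C@H](CCC=C(C)C)CCC[Zr](Cl)(C1C=CC=C1)C1C=CC=C1 | intermediate
10 | (6R)-9-iodo-2,6-dimethylnon-2-ene | C[C@H](CCC=C(C)C)CCCI | intermediate
11 | [(4S)-4,8-dimethylnon-7-en-1-yl]lithium (same spatial arrangement as 10; the letter changes by CIP only) | C[C@H](CCC=C(C)C)CCC[Li] | intermediate
12 | lithium bis[(4R)-4,8-dimethylnon-7-en-1-yl]cuprate | C[C@H](CCC=C(C)C)CCC[Cu-]CCC[C@H](C)CCC=C(C)C.[Li+] | intermediate
13 | (2R,3R,4S)-2-[(4S)-4,8-dimethylnon-7-en-1-yl]-3-hydroxy-4-methylhexanoic acid | CC[C@H](C)[C@@H](O)[C@@H](CCC[C@H](C)CCC=C(C)C)C(=O)O | intermediate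
14 | (5R,6R)-6-[(2S)-butan-2-yl]-5-[(4S)-4,8-dimethylnon-7-en-1-yl]-2,2-dimethyl-1,3-dioxan-4-one | CC[C@H](C)[C@H]1OC(C)(C)OC(=O)[C@@H]1CCC[C@H](C)CCC=C(C)C | intermediate
15 | (5R,6R)-6-[(2S)-butan-2-yl]-5-[(4S)-6-(5,5-dimethyl-1,2,4-trioxolan-3-yl)-4-methylhexyl]-2,2-dimethyl-1,3-dioxan-4-one (both epimers at the trioxolane carbon) | CC[C@H](C)[C@H]1OC(C)(C)OC(=O)[C@@H]1CCC[C@H](C)CCC2OOC(C)(C)O2 | intermediate
16 | (4S)-7-[(5R,6R)-6-[(2S)-butan-2-yl]-2,2-dimethyl-4-oxo-1,3-dioxan-5-yl]-4-methylheptanal | CC[C@H](C)[C@H]1OC(C)(C)OC(=O)[C@@H]1CCC[C@H](C)CCC=O | intermediate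
17 | (4S)-7-[(5R,6R)-6-[(2S)-butan-2-yl]-2,2-dimethyl-4-oxo-1,3-dioxan-5-yl]-4-methylheptanoic acid | CC[C@H](C)[C@H]1OC(C)(C)OC(=O)[C@@H]1CCC[C@H](C)CCC(=O)O | intermediate
18 | methyl (3R)-3-hydroxybutanoate | C[C@@H](O)CC(=O)OC | starting material
19 | tert-butyl (5R)-5-hydroxy-3-oxohexanoate | C[C@@H](O)CC(=O)CC(=O)OC(C)(C)C | intermediate
20 | (6R)-6-methyloxane-2,4-dione (enol form: (6R)-4-hydroxy-6-methyl-5,6-dihydro-2H-pyran-2-one) | C[C@@H]1CC(=O)CC(=O)O1 | intermediate
21 | (2R)-2-methyl-6-oxo-3,6-dihydro-2H-pyran-4-yl (4S)-7-[(5R,6R)-6-[(2S)-butan-2-yl]-2,2-dimethyl-4-oxo-1,3-dioxan-5-yl]-4-methylheptanoate | CC[C@H](C)[C@H]1OC(C)(C)OC(=O)[C@@H]1CCC[C@H](C)CCC(=O)OC2=CC(=O)O[C@H](C)C2 | intermediate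
22 | (5R,6R)-6-[(2S)-butan-2-yl]-5-[(4S)-7-[(6R)-4-hydroxy-6-methyl-2-oxo-5,6-dihydro-2H-pyran-3-yl]-4-methyl-7-oxoheptyl]-2,2-dimethyl-1,3-dioxan-4-one | CC[C@H](C)[C@H]1OC(C)(C)OC(=O)[C@@H]1CCC[C@H](C)CCC(=O)C2=C(O)C[C@@H](C)OC2=O | intermediate
23 | (2R,6S)-2-[(1R,2S)-1-hydroxy-2-methylbutyl]-9-[(6R)-4-hydroxy-6-methyl-2-oxo-5,6-dihydro-2H-pyran-3-yl]-6-methyl-9-oxononanoic acid (CNP0392340.1) | CC[C@H](C)[C@@H](O)[C@@H](CCC[C@H](C)CCC(=O)C1=C(O)C[C@@H](C)OC1=O)C(=O)O | target

## Step count and risks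

Total step count: 12. Longest linear sequence: 8 (steps 1, 2, 3, 4, 7, 8, 9, 12).

**Step 7 (most likely to fail).** The cuprate may attack C3 instead of C2, or the sparingly soluble lithium epoxy-carboxylate may react sluggishly. The fallback sets out from epoxy alcohol 5 and iodide 10 and comes back at 13. Cuprate 12, made from 10 as in step 7, opens the lithium alkoxide of 5 at C2 in Et2O at −40 → 0 °C; this is the usual C2-selective opening of 3-branched trans-2,3-epoxy alcohols, again with inversion. The product is (2S,3R,4S)-2-[(4S)-4,8-dimethylnon-7-en-1-yl]-4-methylhexane-1,3-diol F1. A brief NaIO4 wash removes any 1,2-diol regioisomer. Selective oxidation of the primary hydroxyl of F1 (TEMPO cat., PhI(OAc)2, MeCN/H2O) gives 13; the oxidation level is raised after the C–C bond is made, and step 4 is not needed.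

**Step 12.** The O→C acyl shift may stall, or DMAP may attack the dioxanone carbonyl. The fallback sets out from acid 17 and hydroxy ester 18 and comes back at 22, building the pyrandione onto the chain by Dieckmann cyclisation. Acid 17 is condensed with Meldrum's acid (DCC, DMAP cat., CH2Cl2, 0 °C) to 5-[(4S)-7-[(5R,6R)-6-[(2S)-butan-2-yl]-2,2-dimethyl-4-oxo-1,3-dioxan-5-yl]-1-hydroxy-4-methylheptylidene]-2,2-dimethyl-1,3-dioxane-4,6-dione F2. Heating F2 with 18 in toluene at 80 °C gives methyl (3R)-3-{[(6S)-9-[(5R,6R)-6-[(2S)-butan-2-yl]-2,2-dimethyl-4-oxo-1,3-dioxan-5-yl]-6-methyl-3-oxononanoyl]oxy}butanoate F3. KOtBu in THF/t-BuOH at 0 °C closes the ring to 22, which is hydrolysed as in the second stage of step 12.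

**Step 9.** The acetonide may not survive the aqueous chlorite stage. The fallback sets out from 13 and comes back at 17, cleaving first and protecting afterwards. Unprotected 13 is ozonised (O3, CH2Cl2, −78 °C) to (2R,3R,4S)-2-[(4S)-6-(5,5-dimethyl-1,2,4-trioxolan-3-yl)-4-methylhexyl]-3-hydroxy-4-methylhexanoic acid F4. PPh3 reduces it to (2R,3R,4S)-3-hydroxy-4-methyl-2-[(4S)-4-methyl-7-oxoheptyl]hexanoic acid F5. Pinnick oxidation gives (2R,6S)-2-[(1R,2S)-1-hydroxy-2-methylbutyl]-6-methylnonanedioic acid F6. Treating F6 with 2-methoxypropene/PPTS closes the dioxanone; only the β-hydroxy acid can form the six-membered acetonide, and the remote carboxyl is recovered free on aqueous work-up, giving 17.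

Further compounds

F1 | step 7 | (2S,3R,4S)-2-[(4S)-4,8-dimethylnon-7-en-1-yl]-4-methylhexane-1,3-diol | CC[C@H](C)[C@@H](O)[C@@H](CCC[C@H](C)CCC=C(C)C)CO
F2 | step 12 | 5-[(4S)-7-[(5R,6R)-6-[(2S)-butan-2-yl]-2,2-dimethyl-4-oxo-1,3-dioxan-5-yl]-1-hydroxy-4-methylheptylidene]-2,2-dimethyl-1,3-dioxane-4,6-dione | CC[C@H](C)[C@H]1OC(C)(C)OC(=O)[C@@H]1CCC[C@H](C)CCC(O)=C2C(=O)OC(C)(C)OC2=O
F3 | step 12 | methyl (3R)-3-{[(6S)-9-[(5R,6R)-6-[(2S)-butan-2-yl]-2,2-dimethyl-4-oxo-1,3-dioxan-5-yl]-6-methyl-3-oxononanoyl]oxy}butanoate | CC[C@H](C)[C@H]1OC(C)(C)OC(=O)[C@@H]1CCC[C@H](C)CCC(=O)CC(=O)O[C@H](C)CC(=O)OC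
F4 | step 9 | (2R,3R,4S)-2-[(4S)-6-(5,5-dimethyl-1,2,4-trioxolan-3-yl)-4-methylhexyl]-3-hydroxy-4-methylhexanoic acid | CC[C@H](C)[C@@H](O)[C@@H](CCC[C@H](C)CCC1OOC(C)(C)O1)C(=O)O
F5 | step 9 | (2R,3R,4S)-3-hydroxy-4-methyl-2-[(4S)-4-methyl-7-oxoheptyl]hexanoic acid | CC[C@H](C)[C@@H](O)[C@@H](CCC[C@H](C)CCC=O)C(=O)O
F6 | step 9 | (2R,6S)-2-[(1R,2S)-1-hydroxy-2-methylbutyl]-6-methylnonanedioic acid | CC[C@H](C)[C@@H](O)[C@@H](CCC[C@H](C)CCC(=O)O)C(=O)O
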